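all flasks: initiator 0.25 mM

| run | free monomer | protic impurity | remark | time |
|---|---|---|---|---|
| Tuesday's | 0.027 M | 1.9 mM | run made earlier |  |
| Wednesday's | 0.042 M | 1.9 mM | run made earlier |  |
| Monday's | 0.019 M | 3.8 mM | run made earlier |  |
| flask | 0.019 M | 1.90 mM |  | 4.0 h |

| run | time / h | monomer in chains / % | free monomer / % |
|---|---|---|---|
| Tuesday's | 0.667 | 13.9 | 78.7 |
| Tuesday's | 1.33 | 25.2 | 67.1 |
| Tuesday's | 2.00 | 35.0 | 56.8 |
| Tuesday's | 2.50 | 41.8 | 50.5 |
| Wednesday's | 0.333 | 6.8 | 87.4 |
| Wednesday's | 0.833 | 17.3 | 77.4 |
| Wednesday's | 1.50 | 28.6 | 66.0 |
| Wednesday's | 2.50 | 42.9 | 51.9 |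
| Monday's | 0.200 | 3.4 | 75.9 |
| Monday's | 0.417 | 7.5 | 72.0 |
| Monday's | 1.00 | 17.1 | 62.0 |
| Monday's | 2.50 | 36.0 | 42.7 |

(scatter of a reading: 0.3 percentage points)

- the average divides the monomer in chains by the number of chains begun, living and dead together
- the earlier runs do not show the number of chains; that part of a forecast is a guess

- average number of monomer units in a chain (chains begun, living or dead) at 4.0 h
- part of the free monomer that has reacted at 4.0 h

1. I count in mM: the average asked is one amount over another, monomer in chains over chains begun.
2. In Tuesday's, Wednesday's and Monday's runs, free monomer plus monomer in chains holds flat below the charge. That gap, less the protic impurity, reads 0.193 mM, 0.378 mM and 0.162 mM.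
3. I take this excess as initiator lost without a chain, one monomer each. A percentage point is worth fewer mM in a small charge, so I weight each run by one over its charge squared. This gives a rough 0.197 mM.
4. One chain per initiator is my zero. Measured from it, the part of the initiator that begins a chain reads 21.3%: the starting share (initiator efficiency). I then reckon this flask at 0.0533 mM of chains.
5. Tuesday's run, with the same initiator as this flask, reads a fall of free monomer of 0.242 h⁻¹. Taking that rate for this flask, I reckon 10.5 mM in chains by 4.0 h. I reckon an average of 197 and 66.2% reacted.
6. The forecast says 42 and 66.3%, with chains “one per initiator (a guess)”, which differs from my average.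
7. The flask gives 238 and 66.3%.

    free monomer + living end → monomer in chains + living end, rate k1*[living end]*[free monomer] (k = 92.0 L mol⁻¹ min⁻¹)
    protic impurity + free monomer → quenched substrate (k = 25.0 L mol⁻¹ min⁻¹)
    free monomer + initiator → living end + monomer in chains (k = 6.20 L mol⁻¹ min⁻¹)
    free monomer + initiator → spent initiator (k = 29.0 L mol⁻¹ min⁻¹)

8. My 197 stands below the flask's average. I carry the starting share 21.3% to a neighbour of this flask with 0.048 M of free monomer and the same initiator, protic impurity and time, so I reckon again 0.0533 mM of chains. For that neighbour I reckon 28.5 mM in chains, an average of 535 and 63.7% reacted. The neighbour gives 647 and 63.8%.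

(The numbers in the tables were generated by integration with constants of no real substance, noise included.)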